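Hypholomine B 18 ⇐ tetrabenzyl ether 17 by global debenzylation; ring B (the 4-hydroxy-2-pyranone on C3) ⇐ a carboxyl carbon on C3 plus a four-carbon acetoacetate unit; the styryl arm ⇐ vinylogous aldol condensation at the C6 methyl group of ring A.
The strategy rests on the C3–C3a bond, which joins the stereocentre C3 of the dihydrofuran to C3a of the fused pyranone ring A while C3 also carries C6' of ring B. This is the pattern left when the pyranone carbon shifts from a ketone carbon to its α-carbon, the ketone carbon ending as the carboxyl carbon (later C6').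
Key disconnection: dihydrofuran ester 9 ⇐ oxidative ring contraction (trivalent iodine) of the flavanone-like (S)-2-aryl-2,3-dihydropyrano[4,3-b]pyran-4,5-dione 6; 6 ⇐ asymmetric conjugate arylation of bicyclic enone 4, made from dehydroacetic acid.
Order of ring formation: ring A (bought as dehydroacetic acid) → 4-pyranone ring (step 2) → dihydrofuran by contraction of that ring (step 4) → ring B (step 8).

Key step: step 4

Remark on numbering: 6–8 carry pyrano[4,3-b]pyran numbering (O1, C2, C3, C4, C4a, C5, O6, C7, C8, C8a); from 9 on furo[3,2-c]pyran numbering is used (O1, C2, C3, C3a, C4, O5, C6, C7, C7a), so C4a of 6 becomes C3a of 9; primed atoms belong to ring B.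
Assumption: the arylation of 4 is taken to follow the facial sense known for chromone with this ligand class ((S)-ligand gives (R)-flavanone), hence the (R)-ligand for the 2S series; if the first run shows the opposite sense, the ligand antipode is used.
Remark on protecting groups: the catechols are carried as benzyl ethers, which can be removed at −78 °C at the end.

Step 1
Reactants: 1 dehydroacetic acid; 2 N,N-dimethylformamide dimethyl acetal
Product: 3 (E)-3-[3-(dimethylamino)prop-2-enoyl]-4-hydroxy-6-methyl-2H-pyran-2-one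
Conditions: 2 (1.2 equiv), PhMe, 80 °C
Reagents that add atoms: none
Why: Enaminone formation: the acetyl methyl group, the most acidic C–H of the chelated tricarbonyl system, condenses with the amide acetal to the E-enaminone, and no stereocentre is formed.

Step 2
Reactants: 3 (E)-3-[3-(dimethylamino)prop-2-enoyl]-4-hydroxy-6-methyl-2H-pyran-2-one
Product: 4 7-methyl-4H,5H-pyrano[4,3-b]pyran-4,5-dione
Conditions: conc. HCl, CH2Cl2, 40 °C
Reagents that add atoms: none
Why: Acid-mediated 6-endo-trig addition of the 4-hydroxyl to the protonated enaminone and loss of dimethylamine (the usual chromone synthesis from o-hydroxyaryl enaminones) should close the 4-pyranone ring; no stereocentre is formed.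

Step 3
Reactants: 4 7-methyl-4H,5H-pyrano[4,3-b]pyran-4,5-dione; 5 3,4-bis(benzyloxy)phenylboronic acid
Product: 6 (S)-2-[3,4-bis(benzyloxy)phenyl]-7-methyl-2,3-dihydro-4H,5H-pyrano[4,3-b]pyran-4,5-dione
Conditions: 5 (2 equiv), Pd(OCOCF3)2 (5 mol %), (R)-t-BuPyOx [(R)-4-tert-butyl-2-(pyridin-2-yl)-4,5-dihydrooxazole, 6 mol %], NH4PF6 (30 mol %), H2O (5 equiv), ClCH2CH2Cl, 60 °C
Reagents that add atoms: none
Why: Palladium-catalysed asymmetric conjugate addition of an arylboronic acid to a chromone-type enone: the cationic aryl complex of divalent palladium with the pyridine–oxazoline ligand inserts the C2=C3 bond on the face left open by the tert-butyl group, which should set C2 as S by irreversible C–C bond formation without base, and water protonates the palladium enolate.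

Step 4
Reactants: 6 (S)-2-[3,4-bis(benzyloxy)phenyl]-7-methyl-2,3-dihydro-4H,5H-pyrano[4,3-b]pyran-4,5-dione
Product: 9 methyl (2S,3S)-2-[3,4-bis(benzyloxy)phenyl]-6-methyl-4-oxo-2,3-dihydro-4H-furo[3,2-c]pyran-3-carboxylate, via methyl enol ether 7 (not isolated), via trans C3-iodanyl dimethyl ketal 8 (not isolated)
Conditions: PhI(OH)OTs (1.2 equiv), HC(OMe)3, H2SO4 (cat.), 0 °C → rt
Reagents that add atoms: trimethyl orthoformate, COC(OC)OC; [hydroxy(tosyloxy)iodo]benzene, Cc1ccc(cc1)S(=O)(=O)OI(O)c1ccccc1 (its atoms stay only in 8)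
Why: Proposed new method: in HC(OMe)3 and acid the C4 ketone of 6 should give methyl enol ether 7, PhI(OH)OTs (trivalent iodine) should attack C3 of 7 on the face anti to the C2 aryl group, and methanol completes ketal 8, in which the C3–I bond lies equatorial and antiperiplanar to the C4–C4a bond. C4a, the nucleophilic α-carbon of the 4-alkoxy-2-pyranone, then shifts from C4 to C3 with loss of iodobenzene and inversion at C3, while the two methoxy groups stabilise C4 as a dimethoxycarbenium ion that collapses to the methyl ester. The closest known reaction type is the contraction of flavanones to methyl trans-2-aryl-2,3-dihydrobenzofuran-3-carboxylates with PhI(OH)OTs or Tl(NO3)3 in trimethyl orthoformate, in which a benzenoid carbon migrates and C2 keeps its configuration; new here is that the migrating carbon belongs to a pyranone. The dihydrofuran is closed not by cyclisation but by contraction of the dihydropyranone through a suprafacial 1,2-shift (a 3-exo-tet attack of C4a on C3 through a bridged ion), which forms the C3–C3a bond. C3 is set as S under substrate control, since iodine enters anti to the C2 substituent and is displaced with inversion, which places the ester trans to the aryl group, also the more stable arrangement; C2 is not touched. The step needs C4a to migrate in preference to the C2 aryl group and to plain α-methoxylation or dehydrogenation, which prior ketalisation (donor push at C4), the geometry of 8 (C3–I anti to C4–C4a but gauche to the aryl group) and the poor ability of the vinylogous ester oxygen O1 to stabilise a C2 cation should secure.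

Step 5
Reactants: 9 methyl (2S,3S)-2-[3,4-bis(benzyloxy)phenyl]-6-methyl-4-oxo-2,3-dihydro-4H-furo[3,2-c]pyran-3-carboxylate
Product: 10 (2S,3S)-2-[3,4-bis(benzyloxy)phenyl]-6-methyl-4-oxo-2,3-dihydro-4H-furo[3,2-c]pyran-3-carboxylic acid
Conditions: Me3SnOH (5 equiv), ClCH2CH2Cl, 80 °C; then 1 M HCl
Reagents that add atoms: trimethyltin hydroxide, C[Sn](C)(C)O
Why: Tin hydroxide cleavage of a methyl ester under nearly neutral conditions should spare the pyranone lactone and avoid enolate-driven loss of O1 from C2; C3 can epimerise but trans is the stable arrangement.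

Step 6
Reactants: 10 (2S,3S)-2-[3,4-bis(benzyloxy)phenyl]-6-methyl-4-oxo-2,3-dihydro-4H-furo[3,2-c]pyran-3-carboxylic acid; 11 3,4-bis(benzyloxy)benzaldehyde
Product: 13 (2S,3S)-2-[3,4-bis(benzyloxy)phenyl]-6-[(E)-2-[3,4-bis(benzyloxy)phenyl]ethenyl]-4-oxo-2,3-dihydro-4H-furo[3,2-c]pyran-3-carboxylic acid, via hydroxy acid 12 (not isolated)
Conditions: LiN(SiMe3)2 (2.2 equiv), THF, −78 °C; 11, −78 → −40 °C; 1 M HCl; then TsOH·H2O (cat.), PhMe, 60 °C
Reagents that add atoms: none
Why: Vinylogous aldol addition then dehydration: the first equivalent of base gives the carboxylate, which shields the C3–H from enolisation, the second deprotonates the C6 methyl group to the extended enolate of the 2-pyranone, and acid-catalysed loss of water from the p-alkoxybenzylic alcohol should give the conjugated E-alkene under thermodynamic control.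

Step 7
Reactants: 13 (2S,3S)-2-[3,4-bis(benzyloxy)phenyl]-6-[(E)-2-[3,4-bis(benzyloxy)phenyl]ethenyl]-4-oxo-2,3-dihydro-4H-furo[3,2-c]pyran-3-carboxylic acid; 14 1-methoxy-1,3-bis(trimethylsilyloxy)buta-1,3-diene
Product: 16 methyl 5-[(2S,3S)-2-[3,4-bis(benzyloxy)phenyl]-6-[(E)-2-[3,4-bis(benzyloxy)phenyl]ethenyl]-4-oxo-2,3-dihydro-4H-furo[3,2-c]pyran-3-yl]-3,5-dioxopentanoate, via acid chloride 15 (not isolated)
Conditions: (COCl)2, DMF (cat.), CH2Cl2, 0 °C → rt; evaporate; 14 (1.5 equiv), CH2Cl2, −78 °C → rt; 1 M HCl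
Reagents that add atoms: oxalyl chloride, O=C(Cl)C(=O)Cl (supplies only the chlorine of 15)
Why: γ-Acylation of a 1,3-bis(silyl enol ether) by an acid chloride: the acid chloride is made without base so that no ketene forms at C3, it should acylate the terminal carbon of the acetoacetate bis(silyl enol ether), and aqueous acid frees the 3,5-dioxo ester.

Step 8
Reactants: 16 methyl 5-[(2S,3S)-2-[3,4-bis(benzyloxy)phenyl]-6-[(E)-2-[3,4-bis(benzyloxy)phenyl]ethenyl]-4-oxo-2,3-dihydro-4H-furo[3,2-c]pyran-3-yl]-3,5-dioxopentanoate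
Product: 17 (2S,3S)-2-[3,4-bis(benzyloxy)phenyl]-6-[(E)-2-[3,4-bis(benzyloxy)phenyl]ethenyl]-3-(4-hydroxy-2-oxo-2H-pyran-6-yl)-2,3-dihydro-4H-furo[3,2-c]pyran-4-one
Conditions: DBU (1.5 equiv), PhMe, rt → 60 °C; then 1 M HCl
Reagents that add atoms: none
Why: Triketide-type lactonisation to a 4-hydroxy-2-pyranone: DBU enolises the 1,3-diketone between its carbonyl groups and the 5-enol oxygen closes onto the methyl ester (6-exo-trig) to form ring B, while the diketonate formed first shields the C3–H so that the trans arrangement is kept.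

Step 9
Reactants: 17 (2S,3S)-2-[3,4-bis(benzyloxy)phenyl]-6-[(E)-2-[3,4-bis(benzyloxy)phenyl]ethenyl]-3-(4-hydroxy-2-oxo-2H-pyran-6-yl)-2,3-dihydro-4H-furo[3,2-c]pyran-4-one
Product: 18 hypholomine B
Conditions: BCl3 (10 equiv), C6HMe5 (12 equiv), CH2Cl2, −78 °C; MeOH/CHCl3 quench at −78 °C
Reagents that add atoms: none
Why: Lewis-acid debenzylation with a cation scavenger: BCl3 cleaves aryl benzyl ethers at −78 °C and pentamethylbenzene takes up the benzyl cations, which should leave the styryl double bond, both pyranones and both stereocentres untouched, the catechols being held as chloroborates that lower the tendency of the C2–O1 bond to ionise.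

Compound list
1 | dehydroacetic acid (3-acetyl-4-hydroxy-6-methyl-2H-pyran-2-one) | CC(=O)c1c(O)cc(C)oc1=O | starting material
2 | N,N-dimethylformamide dimethyl acetal | COC(OC)N(C)C | starting material
3 | (E)-3-[3-(dimethylamino)prop-2-enoyl]-4-hydroxy-6-methyl-2H-pyran-2-one | CN(C)/C=C/C(=O)c1c(O)cc(C)oc1=O | intermediate
4 | 7-methyl-4H,5H-pyrano[4,3-b]pyran-4,5-dione | CC1=CC2=C(C(=O)O1)C(=O)C=CO2 | intermediate
5 | 3,4-bis(benzyloxy)phenylboronic acid | OB(O)c1ccc(OCc2ccccc2)c(OCc2ccccc2)c1 | starting material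
6 | (S)-2-[3,4-bis(benzyloxy)phenyl]-7-methyl-2,3-dihydro-4H,5H-pyrano[4,3-b]pyran-4,5-dione | O=C1C[C@@H](c2ccc(OCc3ccccc3)c(OCc3ccccc3)c2)Oc2cc(C)oc(=O)c12 | intermediate
7 | (S)-2-[3,4-bis(benzyloxy)phenyl]-4-methoxy-7-methyl-2H,5H-pyrano[4,3-b]pyran-5-one (methyl enol ether, not isolated) | COC1=C[C@@H](c2ccc(OCc3ccccc3)c(OCc3ccccc3)c2)Oc2cc(C)oc(=O)c12 | intermediate
8 | (2R,3R)-2-[3,4-bis(benzyloxy)phenyl]-4,4-dimethoxy-7-methyl-3-[phenyl(tosyloxy)-λ3-iodanyl]-3,4-dihydro-2H,5H-pyrano[4,3-b]pyran-5-one (iodine trans to the aryl group, not isolated; C2 is unchanged in space, its descriptor changes because of the iodine) | COC1(OC)[C@H](I(c2ccccc2)OS(=O)(=O)c2ccc(C)cc2)[C@@H](c2ccc(OCc3ccccc3)c(OCc3ccccc3)c2)Oc2cc(C)oc(=O)c12 | intermediate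
9 | methyl (2S,3S)-2-[3,4-bis(benzyloxy)phenyl]-6-methyl-4-oxo-2,3-dihydro-4H-furo[3,2-c]pyran-3-carboxylate (trans) | COC(=O)[C@H]1c2c(cc(C)oc2=O)O[C@@H]1c1ccc(OCc2ccccc2)c(OCc2ccccc2)c1 | intermediate
10 | (2S,3S)-2-[3,4-bis(benzyloxy)phenyl]-6-methyl-4-oxo-2,3-dihydro-4H-furo[3,2-c]pyran-3-carboxylic acid | OC(=O)[C@H]1c2c(cc(C)oc2=O)O[C@@H]1c1ccc(OCc2ccccc2)c(OCc2ccccc2)c1 | intermediate
11 | 3,4-bis(benzyloxy)benzaldehyde | O=Cc1ccc(OCc2ccccc2)c(OCc2ccccc2)c1 | starting material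
12 | (2S,3S)-2-[3,4-bis(benzyloxy)phenyl]-6-[2-[3,4-bis(benzyloxy)phenyl]-2-hydroxyethyl]-4-oxo-2,3-dihydro-4H-furo[3,2-c]pyran-3-carboxylic acid (both carbinol epimers, not isolated) | OC(=O)[C@H]1c2c(cc(CC(O)c3ccc(OCc4ccccc4)c(OCc4ccccc4)c3)oc2=O)O[C@@H]1c1ccc(OCc2ccccc2)c(OCc2ccccc2)c1 | intermediate
13 | (2S,3S)-2-[3,4-bis(benzyloxy)phenyl]-6-[(E)-2-[3,4-bis(benzyloxy)phenyl]ethenyl]-4-oxo-2,3-dihydro-4H-furo[3,2-c]pyran-3-carboxylic acid | OC(=O)[C@H]1c2c(cc(/C=C/c3ccc(OCc4ccccc4)c(OCc4ccccc4)c3)oc2=O)O[C@@H]1c1ccc(OCc2ccccc2)c(OCc2ccccc2)c1 | intermediate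
14 | 1-methoxy-1,3-bis(trimethylsilyloxy)buta-1,3-diene | COC(O[Si](C)(C)C)=CC(=C)O[Si](C)(C)C | starting material
15 | (2S,3S)-2-[3,4-bis(benzyloxy)phenyl]-6-[(E)-2-[3,4-bis(benzyloxy)phenyl]ethenyl]-4-oxo-2,3-dihydro-4H-furo[3,2-c]pyran-3-carbonyl chloride (not isolated) | ClC(=O)[C@H]1c2c(cc(/C=C/c3ccc(OCc4ccccc4)c(OCc4ccccc4)c3)oc2=O)O[C@@H]1c1ccc(OCc2ccccc2)c(OCc2ccccc2)c1 | intermediate
16 | methyl 5-[(2S,3S)-2-[3,4-bis(benzyloxy)phenyl]-6-[(E)-2-[3,4-bis(benzyloxy)phenyl]ethenyl]-4-oxo-2,3-dihydro-4H-furo[3,2-c]pyran-3-yl]-3,5-dioxopentanoate | COC(=O)CC(=O)CC(=O)[C@H]1c2c(cc(/C=C/c3ccc(OCc4ccccc4)c(OCc4ccccc4)c3)oc2=O)O[C@@H]1c1ccc(OCc2ccccc2)c(OCc2ccccc2)c1 | intermediate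
17 | (2S,3S)-2-[3,4-bis(benzyloxy)phenyl]-6-[(E)-2-[3,4-bis(benzyloxy)phenyl]ethenyl]-3-(4-hydroxy-2-oxo-2H-pyran-6-yl)-2,3-dihydro-4H-furo[3,2-c]pyran-4-one (tetra-O-benzylhypholomine B) | O=c1cc(O)cc([C@H]2c3c(cc(/C=C/c4ccc(OCc5ccccc5)c(OCc5ccccc5)c4)oc3=O)O[C@@H]2c2ccc(OCc3ccccc3)c(OCc3ccccc3)c2)o1 | intermediate
18 | hypholomine B, (2S,3S)-2-(3,4-dihydroxyphenyl)-6-[(E)-2-(3,4-dihydroxyphenyl)ethenyl]-3-(4-hydroxy-2-oxo-2H-pyran-6-yl)-2,3-dihydro-4H-furo[3,2-c]pyran-4-one | O=c1cc(O)cc([C@H]2c3c(cc(/C=C/c4ccc(O)c(O)c4)oc3=O)O[C@@H]2c2ccc(O)c(O)c2)o1 | target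

Total step count: 9. Longest linear sequence: 9 steps (1 → 18); 2, 5, 11 and 14 are bought.

Steps most likely to fail

1. Step 4 (new method).
What may go wrong: the C2 aryl group may migrate instead of C4a (2→3 shift to an isoflavone-type product), or no migration may occur (methanolysis of the C3–I bond or dehydrogenation), because the pyranone carbon may be a poorer migrating group than a benzenoid carbon. The C2–O1 bond may open under acid at the enol ether stage, with loss of enantiomeric purity. The benzyloxy-substituted arene may be oxidised.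
Fallback, known chemistry, from 1 and 11, back at 9: deacetylation of 1 (90% H2SO4, 130 °C) gives 4-hydroxy-6-methyl-2H-pyran-2-one F1. A Wittig reaction of 11 with Ph3P=CHCO2Me (PhMe, 80 °C) gives methyl (E)-3-[3,4-bis(benzyloxy)phenyl]prop-2-enoate F2. Oxidative [3+2] cycloaddition of F1 onto F2 with Mn(OAc)3·2H2O (trivalent manganese) in AcOH at 70 °C should give the racemic trans ester F3: the C3 radical of F1 adds to the α-carbon of the cinnamate, the benzylic radical is oxidised to the cation and the 4-oxygen closes the ring. Preparative SFC on a chiral phase then gives 9.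

2. Step 3.
What may go wrong: enantioselectivity may erode with the electron-rich boronic acid; β-alkoxide elimination from the palladium enolate may open the new ring; protodeboronation may outrun insertion.
Fallback, from 1 and 11, back at 6: piperidine-catalysed aldol condensation at the acetyl group (CHCl3, reflux, water separator) gives the chalcone (E)-3-[3-[3,4-bis(benzyloxy)phenyl]prop-2-enoyl]-4-hydroxy-6-methyl-2H-pyran-2-one F4. Acid-mediated oxa-Michael closure of the 4-hydroxyl (H3PO4, AcOH, 80 °C) gives the racemic dihydropyranopyrandione F5, and preparative SFC on a chiral phase gives 6. Compound 6 is then kept away from base and taken on at once.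

3. Step 9.
What may go wrong: the benzylic C2–O1 bond may ionise under the Lewis acid, followed by capture of the cation by the scavenger or loss of the C3 proton; cleavage of all four benzyl ethers may be incomplete.
Fallback, from 10, back at 18 (the benzyl ethers are exchanged for silyl ethers while no alkene is present, so that the last step needs only fluoride): hydrogenolysis of 10 (H2, Pd/C, EtOAc, rt) gives the catechol acid F6. TBSCl and imidazole in DMF give the tris-silyl compound F7, whose silyl ester falls apart in the aqueous AcOH work-up to the bis(silyl ether) acid F8. Steps 6 to 8 are then run in the same way with 3,4-bis(tert-butyldimethylsilyloxy)benzaldehyde F9, through hydroxy acid F10, styryl acid F11, acid chloride F12 and dioxo ester F13, to the tetrakis(silyl ether) of hypholomine B F14. HF·pyridine in THF at 0 °C then frees 18.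

Further compounds
F1 | step 4 | 4-hydroxy-6-methyl-2H-pyran-2-one | Cc1cc(O)cc(=O)o1
F2 | step 4 | methyl (E)-3-[3,4-bis(benzyloxy)phenyl]prop-2-enoate | COC(=O)/C=C/c1ccc(OCc2ccccc2)c(OCc2ccccc2)c1
F3 | step 4 | racemic methyl (2S*,3S*)-2-[3,4-bis(benzyloxy)phenyl]-6-methyl-4-oxo-2,3-dihydro-4H-furo[3,2-c]pyran-3-carboxylate (trans racemate, the 2S,3S enantiomer drawn) | COC(=O)[C@H]1c2c(cc(C)oc2=O)O[C@@H]1c1ccc(OCc2ccccc2)c(OCc2ccccc2)c1
F4 | step 3 | (E)-3-[3-[3,4-bis(benzyloxy)phenyl]prop-2-enoyl]-4-hydroxy-6-methyl-2H-pyran-2-one | Cc1cc(O)c(C(=O)/C=C/c2ccc(OCc3ccccc3)c(OCc3ccccc3)c2)c(=O)o1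
F5 | step 3 | racemic 2-[3,4-bis(benzyloxy)phenyl]-7-methyl-2,3-dihydro-4H,5H-pyrano[4,3-b]pyran-4,5-dione | O=C1CC(c2ccc(OCc3ccccc3)c(OCc3ccccc3)c2)Oc2cc(C)oc(=O)c12
F6 | step 9 | (2S,3S)-2-(3,4-dihydroxyphenyl)-6-methyl-4-oxo-2,3-dihydro-4H-furo[3,2-c]pyran-3-carboxylic acid | OC(=O)[C@H]1c2c(cc(C)oc2=O)O[C@@H]1c1ccc(O)c(O)c1
F7 | step 9 | tert-butyldimethylsilyl (2S,3S)-2-[3,4-bis(tert-butyldimethylsilyloxy)phenyl]-6-methyl-4-oxo-2,3-dihydro-4H-furo[3,2-c]pyran-3-carboxylate (not isolated) | CC(C)(C)[Si](C)(C)OC(=O)[C@H]1c2c(cc(C)oc2=O)O[C@@H]1c1ccc(O[Si](C)(C)C(C)(C)C)c(O[Si](C)(C)C(C)(C)C)c1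
F8 | step 9 | (2S,3S)-2-[3,4-bis(tert-butyldimethylsilyloxy)phenyl]-6-methyl-4-oxo-2,3-dihydro-4H-furo[3,2-c]pyran-3-carboxylic acid | OC(=O)[C@H]1c2c(cc(C)oc2=O)O[C@@H]1c1ccc(O[Si](C)(C)C(C)(C)C)c(O[Si](C)(C)C(C)(C)C)c1
F9 | step 9 | 3,4-bis(tert-butyldimethylsilyloxy)benzaldehyde | O=Cc1ccc(O[Si](C)(C)C(C)(C)C)c(O[Si](C)(C)C(C)(C)C)c1
F10 | step 9 | (2S,3S)-2-[3,4-bis(tert-butyldimethylsilyloxy)phenyl]-6-[2-[3,4-bis(tert-butyldimethylsilyloxy)phenyl]-2-hydroxyethyl]-4-oxo-2,3-dihydro-4H-furo[3,2-c]pyran-3-carboxylic acid (both carbinol epimers, not isolated) | OC(=O)[C@H]1c2c(cc(CC(O)c3ccc(O[Si](C)(C)C(C)(C)C)c(O[Si](C)(C)C(C)(C)C)c3)oc2=O)O[C@@H]1c1ccc(O[Si](C)(C)C(C)(C)C)c(O[Si](C)(C)C(C)(C)C)c1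
F11 | step 9 | (2S,3S)-2-[3,4-bis(tert-butyldimethylsilyloxy)phenyl]-6-[(E)-2-[3,4-bis(tert-butyldimethylsilyloxy)phenyl]ethenyl]-4-oxo-2,3-dihydro-4H-furo[3,2-c]pyran-3-carboxylic acid | OC(=O)[C@H]1c2c(cc(/C=C/c3ccc(O[Si](C)(C)C(C)(C)C)c(O[Si](C)(C)C(C)(C)C)c3)oc2=O)O[C@@H]1c1ccc(O[Si](C)(C)C(C)(C)C)c(O[Si](C)(C)C(C)(C)C)c1
F12 | step 9 | (2S,3S)-2-[3,4-bis(tert-butyldimethylsilyloxy)phenyl]-6-[(E)-2-[3,4-bis(tert-butyldimethylsilyloxy)phenyl]ethenyl]-4-oxo-2,3-dihydro-4H-furo[3,2-c]pyran-3-carbonyl chloride (not isolated) | ClC(=O)[C@H]1c2c(cc(/C=C/c3ccc(O[Si](C)(C)C(C)(C)C)c(O[Si](C)(C)C(C)(C)C)c3)oc2=O)O[C@@H]1c1ccc(O[Si](C)(C)C(C)(C)C)c(O[Si](C)(C)C(C)(C)C)c1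
F13 | step 9 | methyl 5-[(2S,3S)-2-[3,4-bis(tert-butyldimethylsilyloxy)phenyl]-6-[(E)-2-[3,4-bis(tert-butyldimethylsilyloxy)phenyl]ethenyl]-4-oxo-2,3-dihydro-4H-furo[3,2-c]pyran-3-yl]-3,5-dioxopentanoate | COC(=O)CC(=O)CC(=O)[C@H]1c2c(cc(/C=C/c3ccc(O[Si](C)(C)C(C)(C)C)c(O[Si](C)(C)C(C)(C)C)c3)oc2=O)O[C@@H]1c1ccc(O[Si](C)(C)C(C)(C)C)c(O[Si](C)(C)C(C)(C)C)c1
F14 | step 9 | (2S,3S)-2-[3,4-bis(tert-butyldimethylsilyloxy)phenyl]-6-[(E)-2-[3,4-bis(tert-butyldimethylsilyloxy)phenyl]ethenyl]-3-(4-hydroxy-2-oxo-2H-pyran-6-yl)-2,3-dihydro-4H-furo[3,2-c]pyran-4-one | O=c1cc(O)cc([C@H]2c3c(cc(/C=C/c4ccc(O[Si](C)(C)C(C)(C)C)c(O[Si](C)(C)C(C)(C)C)c4)oc3=O)O[C@@H]2c2ccc(O[Si](C)(C)C(C)(C)C)c(O[Si](C)(C)C(C)(C)C)c2)o1
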